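**Retrosynthetic overview**

1. Numbering used below: ring C1–C10, diene C1=C2–C3=C4, CO2H on C4 and C8, =CH2 on C5, C9 quaternary (CH3, CH2C(=O)-3-furyl), C10 the ring CH2 between C9 and C1. The last operations only adjust oxidation levels (C5=O to C5=CH2, CH2OH to CO2H at C8, ester hydrolysis).
2. Ten-membered ring from a four-carbon ring expansion of a cyclohexanone (C5–C10): its C5=C10 silyl enol ether and methyl 2-oxo-2H-pyran-3-carboxylate ([4+2], then loss of CO2) give a cyclohexadiene fused across C5–C10, which inserts C1–C4 with the ester on C4. Fluoride-triggered cleavage of the C5–C10 σ-bond then opens the bicycle.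
3. Key disconnection C9–CH2 (side chain): Mukaiyama–Michael addition of the enol silane of 3-acetylfuran to (R)-4-(silyloxymethyl)-3-methylcyclohex-2-enone, anti to the C8 substituent. It sets the quaternary centre and delivers the regiodefined C5=C10 enol silane.
4. Enabling feature: C5, which carries the exocyclic =CH2, is a masked C=O two ring bonds from C9 (through C10). The furyl C=O and C5 are therefore 1,5-related across C9, and atoms C5–C10 with CH3 on C9 and the carbon substituent on C8 are a 4-substituted 3-methylcyclohex-2-enone whose β-carbon is C9.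
5. Ring order: cyclohexene C5–C10 (catalytic asymmetric Diels–Alder), then the second six-membered ring C10–C1–C2–C3–C4–C5 (pyrone cycloaddition), then the ten-membered ring by opening the shared C5–C10 bond. The furan is bought.

Key step: step 7

Remark: the ring-fusion centres of 12–15 and the carbinol centre of 14–18 are expected as mixtures and are erased in steps 10 and 12, so only the two stereocentres of the target are drawn. Commercial 3-penten-2-one is taken as the E isomer.

**Route**

Step 1
Reactants: 1 (E)-pent-3-en-2-one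
Product: 2 (E)-triisopropyl(penta-1,3-dien-2-yloxy)silane
Conditions: LDA, THF, −78 °C; TIPSOTf, −78 → 0 °C
Reagents that add atoms: triisopropylsilyl trifluoromethanesulfonate, CC(C)[Si](C(C)C)(C(C)C)OS(=O)(=O)C(F)(F)F
Why: Kinetic deprotonation of the methyl group and O-silylation (silyl enol ether formation) should give the cross-conjugated 2-silyloxy diene.

Step 2
Reactants: 2 (E)-triisopropyl(penta-1,3-dien-2-yloxy)silane; 3 2,2,2-trifluoroethyl acrylate
Product: 4 2,2,2-trifluoroethyl (1R,2S)-2-methyl-4-[(triisopropylsilyl)oxy]cyclohex-3-ene-1-carboxylate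
Conditions: chiral oxazaborolidinium triflimide (from α,α-diphenylprolinol, tri-o-tolylboroxine and Tf2NH; the enantiomer that delivers the 1R adduct; 20 mol %), CH2Cl2, −78 °C
Reagents that add atoms: none
Why: Catalytic enantioselective Diels–Alder reaction in which the 2-silyloxy and terminal methyl groups both direct the ester carbon next to the methyl-bearing carbon, endo approach gives the cis adduct, and the catalyst's facial shielding of the acrylate sets the ester-bearing centre (the methyl-bearing centre is erased in step 5).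

Step 3
Reactants: 4 2,2,2-trifluoroethyl (1R,2S)-2-methyl-4-[(triisopropylsilyl)oxy]cyclohex-3-ene-1-carboxylate
Product: 5 [(1R,2R)-2-methyl-4-[(triisopropylsilyl)oxy]cyclohex-3-en-1-yl]methanol
Conditions: LiAlH4, Et2O, −78 → 0 °C
Reagents that add atoms: none
Why: Hydride reduction of the ester removes the acidifying carbonyl before the enone is unveiled, so the stereocentre cannot later epimerise through a dienol, and the TIPS enol ether is inert to LiAlH4.

Step 4
Reactants: 5 [(1R,2R)-2-methyl-4-[(triisopropylsilyl)oxy]cyclohex-3-en-1-yl]methanol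
Product: 6 tert-butyl{[(1R,2R)-2-methyl-4-[(triisopropylsilyl)oxy]cyclohex-3-en-1-yl]methoxy}diphenylsilane
Conditions: TBDPSCl, imidazole, CH2Cl2, 0 °C → rt
Reagents that add atoms: tert-butyl(chloro)diphenylsilane, CC(C)(C)[Si](Cl)(c1ccccc1)c1ccccc1
Why: Standard silylation of the primary alcohol gives an ether that should survive the Lewis acid, fluoride at low temperature, hydride and titanium steps that follow.

Step 5
Reactants: 6 tert-butyl{[(1R,2R)-2-methyl-4-[(triisopropylsilyl)oxy]cyclohex-3-en-1-yl]methoxy}diphenylsilane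
Product: 7 (4R)-4-{[(tert-butyldiphenylsilyl)oxy]methyl}-3-methylcyclohex-2-en-1-one
Conditions: Pd(OAc)2 (1.1 equiv), MeCN, rt → 40 °C
Reagents that add atoms: none
Why: Saegusa–Ito oxidation, in which the oxa-π-allyl palladium species can β-hydride eliminate only toward the methyl-bearing carbon, so the 3-methyl enone forms and the remaining stereocentre (no longer α to a carbonyl) is untouched.

Step 6
Reactants: 8 3-acetylfuran
Product: 9 {[1-(furan-3-yl)ethenyl]oxy}trimethylsilane
Conditions: TMSOTf, Et3N, CH2Cl2, 0 °C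
Reagents that add atoms: trimethylsilyl trifluoromethanesulfonate, C[Si](C)(C)OS(=O)(=O)C(F)(F)F
Why: Soft enolisation and O-silylation of the methyl ketone can give only one enol silane.

Step 7
Reactants: 7 (4R)-4-{[(tert-butyldiphenylsilyl)oxy]methyl}-3-methylcyclohex-2-en-1-one; 9 {[1-(furan-3-yl)ethenyl]oxy}trimethylsilane
Product: 10 2-[(1S,6R)-6-{[(tert-butyldiphenylsilyl)oxy]methyl}-1-methyl-3-[(trimethylsilyl)oxy]cyclohex-2-en-1-yl]-1-(furan-3-yl)ethan-1-one
Conditions: Tf2NH (3 mol %), 9 (1.3 equiv), CH2Cl2, −78 → −40 °C; Et3N quench; used crude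
Reagents that add atoms: none
Why: Mukaiyama–Michael addition: Tf2NH converts a trace of 9 into Me3SiNTf2, which silylates the enone oxygen of 7; enol silane 9 then attacks the methyl-bearing β-carbon (C9) of the oxocarbenium ion and its silyl group is handed on to the next enone, so the furyl ketone is released and the ring carbonyl emerges as its C5=C10 trimethylsilyl enol ether. The closest known reaction type is the silyl triflimide- or TiCl4-promoted Mukaiyama–Michael addition of ketone enol silanes to 3-methylcyclohex-2-enones, which builds quaternary β-carbons. No ring is closed. The new quaternary stereocentre is controlled by the neighbouring C8 centre: the CH2OSi group sits pseudoaxial to avoid A(1,2) strain with the vinylic methyl, and axial attack on the opposite face places CH2C(=O)-furyl trans and CH3 cis to it. The step needs 1,4- over 1,2-addition and no loss of the γ-proton at C8; the bulky O-silyl oxocarbenium, the reversibility of 1,2-addition, the base-free medium at −78 °C and the absence of a carbonyl on the C8 substituent should secure this.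

Step 8
Reactants: 10 2-[(1S,6R)-6-{[(tert-butyldiphenylsilyl)oxy]methyl}-1-methyl-3-[(trimethylsilyl)oxy]cyclohex-2-en-1-yl]-1-(furan-3-yl)ethan-1-one; 11 methyl 2-oxo-2H-pyran-3-carboxylate
Product: 13 methyl (5S,6R)-6-{[(tert-butyldiphenylsilyl)oxy]methyl}-5-[2-(furan-3-yl)-2-oxoethyl]-5-methyl-8a-[(trimethylsilyl)oxy]-4a,5,6,7,8,8a-hexahydronaphthalene-1-carboxylate, via bridged lactone cycloadduct 12 (not isolated)
Conditions: 11 (1.5 equiv), CH2Cl2, 12 kbar, 25 °C; then PhMe, 2,6-di-tert-butylpyridine (cat.), 100 °C
Reagents that add atoms: none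
Why: Inverse-electron-demand Diels–Alder reaction of the electron-poor 2-pyrone with the enol silane followed by retro-[4+2] loss of CO2 (the known behaviour of 3-carbomethoxy-2-pyrone toward enol ethers, silyl enol ethers and ketene acetals): the nucleophilic C10 bonds to C6 of the pyrone and the oxygen-bearing C5 to its ester-bearing C3, which puts the ester on C4 next to C5, while suprafacial addition gives a cis ring fusion whose two new centres (either face) are erased in step 10.

Step 9
Reactants: 13 methyl (5S,6R)-6-{[(tert-butyldiphenylsilyl)oxy]methyl}-5-[2-(furan-3-yl)-2-oxoethyl]-5-methyl-8a-[(trimethylsilyl)oxy]-4a,5,6,7,8,8a-hexahydronaphthalene-1-carboxylate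
Product: 14 methyl (5S,6R)-6-{[(tert-butyldiphenylsilyl)oxy]methyl}-5-[2-(furan-3-yl)-2-hydroxyethyl]-5-methyl-8a-[(trimethylsilyl)oxy]-4a,5,6,7,8,8a-hexahydronaphthalene-1-carboxylate
Conditions: NaBH4, EtOH/THF, −20 °C
Reagents that add atoms: none
Why: Borohydride reduction of the only ketone masks it as a carbinol (epimers, re-oxidised in step 12), so that the ring ketone released in step 10 is the only ketone present in step 11; the esters, the dienoate and the silyl ethers should not react.

Step 10
Reactants: 14 methyl (5S,6R)-6-{[(tert-butyldiphenylsilyl)oxy]methyl}-5-[2-(furan-3-yl)-2-hydroxyethyl]-5-methyl-8a-[(trimethylsilyl)oxy]-4a,5,6,7,8,8a-hexahydronaphthalene-1-carboxylate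
Product: 17 methyl (1E,3Z,6S,7R)-7-{[(tert-butyldiphenylsilyl)oxy]methyl}-6-[2-(furan-3-yl)-2-hydroxyethyl]-6-methyl-10-oxocyclodeca-1,3-diene-1-carboxylate, via ring-fusion alkoxide 15 (not isolated), via ten-membered trienolate 16 (not isolated)
Conditions: TBAF (1.05 equiv), THF, −78 → −20 °C; AcOH, −78 °C
Reagents that add atoms: none
Why: Proposed new method: fluoride removes the tertiary Me3Si group and the bare ammonium alkoxide 15 should break the C5–C10 ring-fusion bond (the only σ-bond whose cleavage leaves a stabilised carbanion), because C10 departs as the terminus of a doubly vinylogous β-keto ester enolate (16) in which the new C5 ketone and the C4 ester share the charge; the cyclohexadiene ring enforces cis geometry at both diene double bonds and low-temperature protonation at the terminal CH (C10) should give the conjugated (1E,3Z) keto dienoate; the closest known reaction types are retro-aldol ring expansions of bicyclic β-hydroxy carbonyl compounds (de Mayo type) and the two-carbon ring expansion of 1-silyloxybicyclo[n.2.0]alkene esters made from enol silanes and propiolates, of which this is the four-carbon, vinylogous analogue.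

Step 11
Reactants: 17 methyl (1E,3Z,6S,7R)-7-{[(tert-butyldiphenylsilyl)oxy]methyl}-6-[2-(furan-3-yl)-2-hydroxyethyl]-6-methyl-10-oxocyclodeca-1,3-diene-1-carboxylate
Product: 18 methyl (1E,3Z,6S,7R)-7-{[(tert-butyldiphenylsilyl)oxy]methyl}-6-[2-(furan-3-yl)-2-hydroxyethyl]-6-methyl-10-methylidenecyclodeca-1,3-diene-1-carboxylate
Conditions: Tebbe reagent (3 equiv), pyridine, THF/PhMe, −40 → 0 °C
Reagents that add atoms: Tebbe reagent (written as its two halves), C=[Ti](C1C=CC=C1)C1C=CC=C1.C[Al](C)Cl
Why: Tebbe methylenation (titanium methylidene [2+2] and cycloreversion) should convert the hindered, cross-conjugated ketone into the exocyclic methylene without conjugate addition; esters react more slowly at or below 0 °C, the free carbinol only consumes one equivalent of reagent, and the low temperature avoids [1,7]-hydrogen shifts of the new triene.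

Step 12
Reactants: 18 methyl (1E,3Z,6S,7R)-7-{[(tert-butyldiphenylsilyl)oxy]methyl}-6-[2-(furan-3-yl)-2-hydroxyethyl]-6-methyl-10-methylidenecyclodeca-1,3-diene-1-carboxylate
Product: 19 methyl (1E,3Z,6S,7R)-7-{[(tert-butyldiphenylsilyl)oxy]methyl}-6-[2-(furan-3-yl)-2-oxoethyl]-6-methyl-10-methylidenecyclodeca-1,3-diene-1-carboxylate
Conditions: activated MnO2, CH2Cl2, rt
Reagents that add atoms: none
Why: MnO2 oxidation of the activated furyl carbinol should restore the furyl ketone and merge the carbinol epimers without touching the triene.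

Step 13
Reactants: 19 methyl (1E,3Z,6S,7R)-7-{[(tert-butyldiphenylsilyl)oxy]methyl}-6-[2-(furan-3-yl)-2-oxoethyl]-6-methyl-10-methylidenecyclodeca-1,3-diene-1-carboxylate
Product: 20 methyl (1E,3Z,6S,7R)-6-[2-(furan-3-yl)-2-oxoethyl]-7-(hydroxymethyl)-6-methyl-10-methylidenecyclodeca-1,3-diene-1-carboxylate
Conditions: TBAF, AcOH, THF, 0 °C → rt
Reagents that add atoms: none
Why: Buffered fluoride desilylation should free the primary alcohol under non-basic conditions, so no alkoxide can add to the dienoate.

Step 14
Reactants: 20 methyl (1E,3Z,6S,7R)-6-[2-(furan-3-yl)-2-oxoethyl]-7-(hydroxymethyl)-6-methyl-10-methylidenecyclodeca-1,3-diene-1-carboxylate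
Product: 21 (1R,2S,4Z,6E)-2-[2-(furan-3-yl)-2-oxoethyl]-7-(methoxycarbonyl)-2-methyl-8-methylidenecyclodeca-4,6-diene-1-carboxylic acid
Conditions: TEMPO (20 mol %), PhI(OAc)2, MeCN/H2O (pH 7 buffer), rt
Reagents that add atoms: water, O
Why: Oxoammonium oxidation (TEMPO with PhI(OAc)2 in aqueous acetonitrile) should take the primary alcohol through the aldehyde hydrate to the acid under near-neutral conditions that spare the triene, the furan and the α-stereocentre.

Step 15
Reactants: 21 (1R,2S,4Z,6E)-2-[2-(furan-3-yl)-2-oxoethyl]-7-(methoxycarbonyl)-2-methyl-8-methylidenecyclodeca-4,6-diene-1-carboxylic acid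
Product: 22 (1E,3Z,6S,7R)-6-[2-(furan-3-yl)-2-oxoethyl]-6-methyl-10-methylidenecyclodeca-1,3-diene-1,7-dicarboxylic acid
Conditions: LiOH, THF/H2O, rt; 1 M HCl to pH 3
Reagents that add atoms: lithium hydroxide, [Li+].[OH-]
Why: Saponification of the conjugated methyl ester at room temperature, where the neighbouring acid is already a carboxylate and its α-centre cannot epimerise, followed by acidification should give the diacid.

**Compound list**

1 | (E)-pent-3-en-2-one | C/C=C/C(C)=O | starting material
2 | (E)-triisopropyl(penta-1,3-dien-2-yloxy)silane | C/C=C/C(=C)O[Si](C(C)C)(C(C)C)C(C)C | intermediate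
3 | 2,2,2-trifluoroethyl acrylate | C=CC(=O)OCC(F)(F)F | starting material
4 | 2,2,2-trifluoroethyl (1R,2S)-2-methyl-4-[(triisopropylsilyl)oxy]cyclohex-3-ene-1-carboxylate | CC(C)[Si](C(C)C)(C(C)C)OC1=C[C@H](C)[C@H](C(=O)OCC(F)(F)F)CC1 | intermediate
5 | [(1R,2R)-2-methyl-4-[(triisopropylsilyl)oxy]cyclohex-3-en-1-yl]methanol | CC(C)[Si](C(C)C)(C(C)C)OC1=C[C@H](C)[C@H](CO)CC1 | intermediate
6 | tert-butyl{[(1R,2R)-2-methyl-4-[(triisopropylsilyl)oxy]cyclohex-3-en-1-yl]methoxy}diphenylsilane | CC(C)[Si](C(C)C)(C(C)C)OC1=C[C@H](C)[C@H](CO[Si](c2ccccc2)(c2ccccc2)C(C)(C)C)CC1 | intermediate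
7 | (4R)-4-{[(tert-butyldiphenylsilyl)oxy]methyl}-3-methylcyclohex-2-en-1-one | O=C1CC[C@@H](CO[Si](c2ccccc2)(c2ccccc2)C(C)(C)C)C(C)=C1 | intermediate
8 | 3-acetylfuran (1-(furan-3-yl)ethan-1-one) | CC(=O)c1ccoc1 | starting material
9 | {[1-(furan-3-yl)ethenyl]oxy}trimethylsilane | C=C(O[Si](C)(C)C)c1ccoc1 | intermediate
10 | 2-[(1S,6R)-6-{[(tert-butyldiphenylsilyl)oxy]methyl}-1-methyl-3-[(trimethylsilyl)oxy]cyclohex-2-en-1-yl]-1-(furan-3-yl)ethan-1-one | C[Si](C)(C)OC1=C[C@@](C)(CC(=O)c2ccoc2)[C@H](CO[Si](c2ccccc2)(c2ccccc2)C(C)(C)C)CC1 | intermediate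
11 | methyl 2-oxo-2H-pyran-3-carboxylate | COC(=O)C1=CC=COC1=O | starting material
12 | bridged lactone cycloadduct (2-oxabicyclo[2.2.2]oct-7-en-3-one; the CO2Me-bearing bridgehead C4 is bonded to C5–OSiMe3, the O-bearing bridgehead C1 to C10; ring-fusion epimers) | COC(=O)C12C=CC(OC1=O)C3C2(O[Si](C)(C)C)CC[C@@H](CO[Si](c4ccccc4)(c4ccccc4)C(C)(C)C)[C@]3(C)CC(=O)c4ccoc4 | intermediate
13 | methyl (5S,6R)-6-{[(tert-butyldiphenylsilyl)oxy]methyl}-5-[2-(furan-3-yl)-2-oxoethyl]-5-methyl-8a-[(trimethylsilyl)oxy]-4a,5,6,7,8,8a-hexahydronaphthalene-1-carboxylate (cis-fused, both ring-fusion diastereomers) | COC(=O)C1=CC=CC2C1(O[Si](C)(C)C)CC[C@@H](CO[Si](c3ccccc3)(c3ccccc3)C(C)(C)C)[C@]2(C)CC(=O)c3ccoc3 | intermediate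
14 | methyl (5S,6R)-6-{[(tert-butyldiphenylsilyl)oxy]methyl}-5-[2-(furan-3-yl)-2-hydroxyethyl]-5-methyl-8a-[(trimethylsilyl)oxy]-4a,5,6,7,8,8a-hexahydronaphthalene-1-carboxylate (carbinol epimers) | COC(=O)C1=CC=CC2C1(O[Si](C)(C)C)CC[C@@H](CO[Si](c3ccccc3)(c3ccccc3)C(C)(C)C)[C@]2(C)CC(O)c3ccoc3 | intermediate
15 | tetrabutylammonium 8a-alkoxide of desilylated 14 (ring-fusion alkoxide) | COC(=O)C1=CC=CC2C1([O-])CC[C@@H](CO[Si](c3ccccc3)(c3ccccc3)C(C)(C)C)[C@]2(C)CC(O)c3ccoc3.CCCC[N+](CCCC)(CCCC)CCCC | intermediate
16 | tetrabutylammonium trienolate of 17 (ten-membered ring, O–C5=C4(CO2Me)–C3=C2–C1=C10) | COC(=O)C1=C([O-])CC[C@@H](CO[Si](c2ccccc2)(c2ccccc2)C(C)(C)C)[C@](C)(CC(O)c2ccoc2)C=CC=C1.CCCC[N+](CCCC)(CCCC)CCCC | intermediate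
17 | methyl (1E,3Z,6S,7R)-7-{[(tert-butyldiphenylsilyl)oxy]methyl}-6-[2-(furan-3-yl)-2-hydroxyethyl]-6-methyl-10-oxocyclodeca-1,3-diene-1-carboxylate | O=C1CC[C@@H](CO[Si](c2ccccc2)(c2ccccc2)C(C)(C)C)[C@](C)(CC(O)c2ccoc2)C/C=C\C=C/1C(=O)OC | intermediate
18 | methyl (1E,3Z,6S,7R)-7-{[(tert-butyldiphenylsilyl)oxy]methyl}-6-[2-(furan-3-yl)-2-hydroxyethyl]-6-methyl-10-methylidenecyclodeca-1,3-diene-1-carboxylate | C=C1CC[C@@H](CO[Si](c2ccccc2)(c2ccccc2)C(C)(C)C)[C@](C)(CC(O)c2ccoc2)C/C=C\C=C/1C(=O)OC | intermediate
19 | methyl (1E,3Z,6S,7R)-7-{[(tert-butyldiphenylsilyl)oxy]methyl}-6-[2-(furan-3-yl)-2-oxoethyl]-6-methyl-10-methylidenecyclodeca-1,3-diene-1-carboxylate | C=C1CC[C@@H](CO[Si](c2ccccc2)(c2ccccc2)C(C)(C)C)[C@](C)(CC(=O)c2ccoc2)C/C=C\C=C/1C(=O)OC | intermediate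
20 | methyl (1E,3Z,6S,7R)-6-[2-(furan-3-yl)-2-oxoethyl]-7-(hydroxymethyl)-6-methyl-10-methylidenecyclodeca-1,3-diene-1-carboxylate | C=C1CC[C@@H](CO)[C@](C)(CC(=O)c2ccoc2)C/C=C\C=C/1C(=O)OC | intermediate
21 | (1R,2S,4Z,6E)-2-[2-(furan-3-yl)-2-oxoethyl]-7-(methoxycarbonyl)-2-methyl-8-methylidenecyclodeca-4,6-diene-1-carboxylic acid | C=C1CC[C@@H](C(=O)O)[C@](C)(CC(=O)c2ccoc2)C/C=C\C=C/1C(=O)OC | intermediate
22 | (1E,3Z,6S,7R)-6-[2-(furan-3-yl)-2-oxoethyl]-6-methyl-10-methylidenecyclodeca-1,3-diene-1,7-dicarboxylic acid | C=C1CC[C@@H](C(=O)O)[C@](C)(CC(=O)c2ccoc2)C/C=C\C=C/1C(=O)O | target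

**Step count and risks**

Total steps: 15. Longest linear sequence: 14 steps (steps 1–5 and 7–15); step 6 is a one-step branch.

Steps most likely to fail:

1. Step 10 (Proposed new method). The alkoxide may fail to fragment, because C–C cleavage has to pay for the strain of the ten-membered trienolate and the trienolate can re-close. It may instead aromatise by proton transfer from C10 and loss of the oxygen substituent. Protonation of the trienolate at the α-carbon instead of the terminus would give the deconjugated isomer. Fallback by known photochemistry instead of an anionic cleavage: starting from 14, irradiation at ≥300 nm in Et2O at −40 °C should open the cyclohexa-1,3-diene by conrotatory 6π electrocyclic ring opening, the way ring-fused cyclohexadienes are opened to cyclodecatrienes, giving the ten-membered silyl trienol ether F1. Brief K2CO3/MeOH at 0 °C should then cleave the O–Si bond and protonate the extended enolate at C10, and the route is rejoined at 17.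

2. Step 8. The trisubstituted enol silane next to the quaternary carbon may be too hindered for the second bond (C4–C5, between two fully substituted carbons), so that desilylation or only single-bond formation results. The cyclohexadiene may also lose silanol and aromatise during CO2 extrusion. Fallback by stepwise ionic annulation instead of cycloaddition: starting from 10, Me3SiNTf2-catalysed vinylogous Mukaiyama–Michael addition to C6 of pyrone 11 at −78 °C and aqueous work-up should give the keto dihydropyranone F2, which has the C10–C1 bond only. Soft enolisation of its acidic lactone–ester C–H with TMSOTf/Et3N should then close the C4–C5 bond by intramolecular Mukaiyama aldol addition to the silyl-activated ring ketone and trap the aldolate as its silyl ether. This gives 12, where the route is rejoined (CO2 loss as in step 8).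

3. Step 11. Carbonyl olefination of the hindered, cross-conjugated ketone may be slow, since it can be partly tied up as a 2H-pyran by oxa-6π closure of the cis-dienone. Attack on the ester or enolisation toward C6 would then compete. Fallback by addition–elimination instead of metal-carbene transfer: starting from 17, Me3SiCH2Li/CeCl3 in THF at −78 °C should add 1,2 to the ring ketone to give the β-hydroxysilane F3. Peterson elimination with KH in THF at 0 °C should then give the methylene compound, and the route is rejoined at 18.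

**Further compounds**

F1 | step 10 | ten-membered silyl trienol ether (Me3SiO–C5=C4(CO2Me)–C3=C2–C1=C10) | COC(=O)C1=C(O[Si](C)(C)C)CC[C@@H](CO[Si](c2ccccc2)(c2ccccc2)C(C)(C)C)[C@](C)(CC(O)c2ccoc2)C=CC=C1
F2 | step 8 | keto dihydropyranone (3,3-disubstituted cyclohexanone carrying a 3-methoxycarbonyl-2-oxo-3,6-dihydro-2H-pyran-6-yl group on C10) | COC(=O)C1C=CC(OC1=O)C2C(=O)CC[C@@H](CO[Si](c3ccccc3)(c3ccccc3)C(C)(C)C)[C@]2(C)CC(=O)c3ccoc3
F3 | step 11 | β-hydroxysilane (C5 carbinol of 17 bearing CH2SiMe3) | C[Si](C)(C)CC1(O)CC[C@@H](CO[Si](c2ccccc2)(c2ccccc2)C(C)(C)C)[C@](C)(CC(O)c2ccoc2)C/C=C\C=C/1C(=O)OC
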